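**Strategy.** The seven-membered carbocycle (C1, C5–C10) is trans-fused to the cyclopropane (C6, C7, C11), too strained to close directly, and its C1 carries the acetal carbon C2 next to the tertiary carbinol C10. Everything rests on making this ring one carbon larger: an eight-membered cyclooctene that still contains C2, built from (S)-linalool, an organocatalytic trans-cyclopropanation, an iridium-catalysed allylation and ring-closing metathesis. Lewis-acid rearrangement of the derived 2,3-epoxy silyl ether then shifts C10 from C2 to C1, contracting the ring, expelling C2 as the formyl group and setting C1 in one operation. Oxa-Michael closure of the oxepane, lactolisation and acetylation finish the route.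

Key step: step 13

Assumption: the SMILES is read literally; H-6 and H-7 are trans, so the cyclopropane is trans-fused to the carbocycle and cis-fused to the oxepane.

Numbering used: carbocycle C1–C5–C6–C7–C8–C9–C10; cyclopropane C6–C7–C11; C2 = acetal carbon on C1; C3=C4 = enol ether (C4 on C5); C12 (oxepane CH2) and C13 (CH2OAc) on C11; C14 = methyl on C10; C15 = oxepane CH2 on C4.

Step 1
Reactants: 1 (S)-(+)-linalool
Product: 2 (S)-linalyl acetate
Conditions: Ac2O, Et3N, DMAP (0.2 equiv), CH2Cl2, 35 °C
Reagents that add atoms: acetic anhydride CC(=O)OC(C)=O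
Why: DMAP-catalysed acylation of the tertiary alcohol; the acetate prevents oxa-Michael addition of the C10 oxygen in steps 3–4 and falls off without an extra step in step 6, while the chiral-pool centre C10 is untouched.

Step 2
Reactants: 2 (S)-linalyl acetate
Product: 3 (S)-3-methyl-6-oxohex-1-en-3-yl acetate
Conditions: O3 (1.0 equiv), pyridine (cat.), CH2Cl2, −78 °C; then Me2S
Reagents that add atoms: ozone [O-][O+]=O
Why: Ozonolysis should be selective for the electron-rich trisubstituted alkene over the hindered vinyl group that is deactivated by the allylic acetate.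

Step 3
Reactants: 3 (S)-3-methyl-6-oxohex-1-en-3-yl acetate; 4 (triphenylphosphoranylidene)acetaldehyde
Product: 5 (3S,6E)-3-methyl-8-oxoocta-1,6-dien-3-yl acetate
Conditions: toluene, 80 °C
Reagents that add atoms: none
Why: Wittig olefination with a stabilised ylide should give the (E)-enal needed for the trans-cyclopropane.

Step 4
Reactants: 5 (3S,6E)-3-methyl-8-oxoocta-1,6-dien-3-yl acetate; 6 diethyl bromomalonate
Product: 7 diethyl (2R,3R)-2-formyl-3-[(3S)-3-acetoxy-3-methylpent-4-en-1-yl]cyclopropane-1,1-dicarboxylate
Conditions: (S)-α,α-diphenylprolinol trimethylsilyl ether (20 mol %), 2,6-lutidine (1.1 equiv), CH2Cl2, 0 °C → rt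
Reagents that add atoms: none
Why: Organocatalytic Michael-initiated ring closure (iminium then enamine); the malonate carbon adds to C7 on the face opposite the diphenyl(silyloxy)methyl group and the enamine displaces bromide, so the catalyst sets C6 and C7 and the (E)-enal geometry makes C5 and C8 trans.

Step 5
Reactants: 7 cyclopropane aldehyde; 8 ethyl (triphenylphosphoranylidene)acetate
Product: 9 diethyl (2R,3R)-2-[(E)-3-ethoxy-3-oxoprop-1-enyl]-3-[(3S)-3-acetoxy-3-methylpent-4-en-1-yl]cyclopropane-1,1-dicarboxylate
Conditions: CH2Cl2, rt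
Reagents that add atoms: none
Why: Wittig olefination with a stabilised ylide gives the (E)-enoate; the trans-cyclopropane aldehyde is the thermodynamic epimer, so C6 is not at risk.

Step 6
Reactants: 9 triester
Product: 10 (E)-3-{(1R,3R)-2,2-bis(hydroxymethyl)-3-[(3S)-3-hydroxy-3-methylpent-4-en-1-yl]cyclopropyl}prop-2-en-1-ol
Conditions: i-Bu2AlH (10 equiv), CH2Cl2, −78 → 0 °C; potassium sodium tartrate work-up
Reagents that add atoms: none
Why: Hydride reduction takes the enoate to the allylic alcohol (1,2-reduction), the malonate to the 1,3-diol and cleaves the acetate, and removing the acceptor groups from C11 before any transition-metal step avoids opening of the vinylcyclopropane.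

Step 7
Reactants: 10 tetraol
Product: 11 acetonide of 10 (spiro 1,3-dioxane on C11; allylic and tertiary hydroxyls free)
Conditions: 2,2-dimethoxypropane, PPTS (5 mol %), acetone, rt
Reagents that add atoms: 2,2-dimethoxypropane COC(C)(C)OC
Why: Acetalisation; only the C12/C13 1,3-diol can form a six-membered cyclic acetal, and the symmetric acetonide keeps C11 non-stereogenic until the oxepane closes.

Step 8
Reactants: 11 acetonide diol
Product: 12 allylic methyl carbonate of 11
Conditions: ClCO2Me, pyridine, CH2Cl2, 0 °C
Reagents that add atoms: methyl chloroformate COC(=O)Cl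
Why: Acylation of the primary allylic alcohol; the tertiary C10 hydroxyl is too hindered to react.

Step 9
Reactants: 12 allylic methyl carbonate; 13 methyl 2-(diethoxyphosphoryl)acetate
Product: 15 methyl (3S)-2-methylene-3-[cyclopropyl]pent-4-enoate (acrylate diene), via phosphonate 14 (not isolated)
Conditions: 13, NaH, THF; [Ir(cod)Cl]2 (2 mol %), (Sa,S,S)-phosphoramidite from (S)-BINOL and bis[(S)-1-phenylethyl]amine (4 mol %), TBD (8 mol %), 35 °C; then 37 % aq. CH2O, K2CO3, 40 °C
Reagents that add atoms: formaldehyde C=O
Why: Iridium-catalysed branched-selective asymmetric allylic alkylation puts the phosphonoacetate carbon (C4) on C5 and leaves the vinyl group (C1), with the C5 configuration set by the ligand (the (Sa,S,S) enantiomer is expected to give the required sense; otherwise its mirror image is used), and the Horner–Wadsworth–Emmons reaction with formaldehyde then erases the C4 centre and installs C15 as the methylene.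

Step 10
Reactants: 15 acrylate diene
Product: 16 cyclooctenol (Z-cyclooctene C5–C1=C2–C10–C9–C8–C7–C6, trans-fused to the cyclopropane)
Conditions: second-generation Hoveyda–Grubbs catalyst (10 mol %), toluene (2 mM), 80 °C
Reagents that add atoms: none
Why: Ring-closing metathesis of the two monosubstituted vinyl groups; the trans-cyclopropane fits an eight-membered ring without strain, the quaternary carbinol and free allylic hydroxyl favour closure, and the 1,1-disubstituted acrylate alkene is a poor metathesis partner.

Step 11
Reactants: 16 cyclooctenol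
Product: 17 syn-epoxy alcohol (epoxide on C1–C2, cis to the C10 hydroxyl)
Conditions: VO(acac)2 (5 mol %), t-BuOOH (1.5 equiv), CH2Cl2, 0 °C
Reagents that add atoms: tert-butyl hydroperoxide CC(C)(C)OO
Why: Hydroxyl-directed vanadium-catalysed epoxidation delivers oxygen to the alkene face syn to the tertiary allylic alcohol, which is the face that leads to the correct C1 after inversion in step 13; the electron-poor acrylate is not epoxidised.

Step 12
Reactants: 17 syn-epoxy alcohol
Product: 18 epoxy triethylsilyl ether
Conditions: Et3SiOTf, 2,6-lutidine, CH2Cl2, −78 °C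
Reagents that add atoms: triethylsilyl trifluoromethanesulfonate CC[Si](CC)(CC)OS(=O)(=O)C(F)(F)F
Why: Silylation of the tertiary alcohol blocks the alkoxide-driven shift of a C10 substituent and turns C10 into a good migrating group.

Step 13
Reactants: 18 epoxy triethylsilyl ether
Product: 19 ring-contracted β-siloxy aldehyde (seven-membered carbocycle, C2 as CHO on C1)
Conditions: MABR, MeAl(OAr)2 with Ar = 4-bromo-2,6-di-tert-butylphenyl (2.2 equiv, from Me3Al and the phenol), CH2Cl2, −78 → −40 °C
Reagents that add atoms: none
Why: MABR binds the epoxide oxygen, the distal C1–O bond ionises, and the siloxy-bearing ring carbon C10 shifts from C2 to C1 anti to the departing oxygen while C2 collapses to the aldehyde, so the eight-membered ring loses C2 and becomes the seven-membered carbocycle. The closest known reaction type is the organoaluminium-promoted rearrangement of 2,3-epoxy silyl ethers to β-siloxy aldehydes (semipinacol type), run here inside a ring as a contraction. No ring is closed by cyclisation: the seven-membered ring arises by a suprafacial 1,2-shift, its trans fusion to the cyclopropane is inherited from the relaxed eight-membered precursor, and the added strain is paid by opening the epoxide. C1 is set by inversion at the epoxide carbon (the epoxide was placed syn to the C10 oxygen in step 11) and C10 migrates with retention, so both centres follow from linalool and the directed epoxidation. The step needs migration of C10 in preference to hydride shift and to ionisation at C2; the high migratory aptitude of an α-siloxy carbon and the deactivation of C2 by the adjacent C–O bond secure this, and a shift of the other ring bond would converge on the same aldehyde. The bulky aluminium phenoxide at low temperature should spare the acetonide, the acrylate and the cyclopropane.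

Step 14
Reactants: 19 β-siloxy aldehyde
Product: 20 diol (C2–OH and allylic C3–OH)
Conditions: i-Bu2AlH (5 equiv), CH2Cl2, −78 °C
Reagents that add atoms: none
Why: Hydride reduction brings the acrylate ester to the allylic alcohol (1,2-reduction) and, unavoidably, the aldehyde to the primary alcohol; both are re-oxidised together in step 15.

Step 15
Reactants: 20 diol
Product: 21 dialdehyde (C2 aldehyde and 2-substituted acrolein C3/C4=C15)
Conditions: Dess–Martin periodinane (2.5 equiv), NaHCO3, CH2Cl2, 0 °C → rt
Reagents that add atoms: none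
Why: Dess–Martin oxidation of both primary alcohols under buffered, non-epimerising conditions; the tertiary centre is silylated and the product is used at once because α-methylene aldehydes self-condense.

Step 16
Reactants: 21 dialdehyde
Product: 23 lactol (oxepane and 2-hydroxy-dihydropyran closed, C13–OH free, C10–OSiEt3), via diol-dialdehyde 22 (not isolated)
Conditions: PPTS (0.3 equiv), MeCN–H2O 10:1, 40 °C
Reagents that add atoms: none
Why: Acetonide hydrolysis frees the two hydroxymethyl groups, of which only the one cis to C5 (C12) can reach C15, so a 7-endo oxa-Michael addition closes the oxepane and fixes C11; the resulting C3 enol is trapped by the C2 aldehyde as the cyclic hemiacetal, while the silyl ether keeps the C10 oxygen from forming a competing hemiacetal.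

Step 17
Reactants: 23 lactol
Product: 24 bis-acetate silyl ether
Conditions: Ac2O, pyridine, DMAP (cat.), CH2Cl2, 0 °C
Reagents that add atoms: acetic anhydride CC(=O)OC(C)=O
Why: Acylation of the primary C13 alcohol and of the equilibrating lactol, which should be trapped as the acetate with OAc pseudoaxial (anomeric effect) and trans to the C1–C10 bond, as in the target.

Step 18
Reactants: 24 bis-acetate silyl ether
Product: 25 CNP0250836.2
Conditions: HF·pyridine, pyridine, THF, 0 °C
Reagents that add atoms: none
Why: Buffered fluoride desilylation frees the tertiary C10 alcohol without touching the acetates or the enol-ether acetal.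

**Compound list**

1 | (S)-(+)-linalool, (3S)-3,7-dimethylocta-1,6-dien-3-ol | CC(C)=CCC[C@](C)(O)C=C | starting material
2 | (S)-linalyl acetate | CC(C)=CCC[C@](C)(OC(C)=O)C=C | intermediate
3 | (S)-3-methyl-6-oxohex-1-en-3-yl acetate | O=CCC[C@](C)(OC(C)=O)C=C | intermediate
4 | (triphenylphosphoranylidene)acetaldehyde | O=CC=P(c1ccccc1)(c1ccccc1)c1ccccc1 | starting material
5 | (3S,6E)-3-methyl-8-oxoocta-1,6-dien-3-yl acetate | O=C/C=C/CC[C@](C)(OC(C)=O)C=C | intermediate
6 | diethyl bromomalonate | CCOC(=O)C(Br)C(=O)OCC | starting material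
7 | diethyl (2R,3R)-2-formyl-3-[(3S)-3-acetoxy-3-methylpent-4-en-1-yl]cyclopropane-1,1-dicarboxylate | O=C[C@@H]1[C@@H](CC[C@](C)(OC(C)=O)C=C)C1(C(=O)OCC)C(=O)OCC | intermediate
8 | ethyl (triphenylphosphoranylidene)acetate | CCOC(=O)C=P(c1ccccc1)(c1ccccc1)c1ccccc1 | starting material
9 | diethyl (2R,3R)-2-[(E)-3-ethoxy-3-oxoprop-1-enyl]-3-[(3S)-3-acetoxy-3-methylpent-4-en-1-yl]cyclopropane-1,1-dicarboxylate | CCOC(=O)/C=C/[C@@H]1[C@@H](CC[C@](C)(OC(C)=O)C=C)C1(C(=O)OCC)C(=O)OCC | intermediate
10 | (E)-3-{(1R,3R)-2,2-bis(hydroxymethyl)-3-[(3S)-3-hydroxy-3-methylpent-4-en-1-yl]cyclopropyl}prop-2-en-1-ol | OC/C=C/[C@@H]1[C@@H](CC[C@](C)(O)C=C)C1(CO)CO | intermediate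
11 | acetonide of 10: trans-cyclopropane spiro-fused to a 2,2-dimethyl-1,3-dioxane, (E)-3-hydroxyprop-1-enyl on C6, (3S)-3-hydroxy-3-methylpent-4-enyl on C7 | OC/C=C/[C@@H]1[C@@H](CC[C@](C)(O)C=C)C12COC(C)(C)OC2 | intermediate
12 | allylic methyl carbonate of 11 | COC(=O)OC/C=C/[C@@H]1[C@@H](CC[C@](C)(O)C=C)C12COC(C)(C)OC2 | intermediate
13 | methyl 2-(diethoxyphosphoryl)acetate | CCOP(=O)(CC(=O)OC)OCC | starting material
14 | branched allylation product: C5 bears vinyl (C1) and CH(PO(OEt)2)CO2Me (C4, both epimers at C4) | C=C[C@H](C(C(=O)OC)P(=O)(OCC)OCC)[C@@H]1[C@@H](CC[C@](C)(O)C=C)C12COC(C)(C)OC2 | intermediate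
15 | acrylate diene: methyl (3S)-2-methylene-3-(cyclopropyl)pent-4-enoate carrying the spiro-acetonide cyclopropane and the (3S)-3-hydroxy-3-methylpent-4-enyl chain | C=C[C@H](C(=C)C(=O)OC)[C@@H]1[C@@H](CC[C@](C)(O)C=C)C12COC(C)(C)OC2 | intermediate
16 | cyclooctenol: (Z)-cyclooctene C5–C1=C2–C10–C9–C8–C7–C6, C10 with methyl and OH, trans-fused spiro-acetonide cyclopropane at C6–C7, methyl acrylate unit on C5 | C=C(C(=O)OC)[C@H]1/C=C\[C@@](C)(O)CC[C@@H]2[C@@H]1C23COC(C)(C)OC3 | intermediate
17 | syn-epoxy alcohol: C1–C2 epoxide of 16, cis to the C10 hydroxyl | C=C(C(=O)OC)[C@H]1[C@H]2O[C@H]2[C@@](C)(O)CC[C@@H]3[C@@H]1C34COC(C)(C)OC4 | intermediate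
18 | triethylsilyl ether of 17 | C=C(C(=O)OC)[C@H]1[C@H]2O[C@H]2[C@@](C)(O[Si](CC)(CC)CC)CC[C@@H]3[C@@H]1C34COC(C)(C)OC4 | intermediate
19 | ring-contracted aldehyde: cycloheptane C1–C5–C6–C7–C8–C9–C10, CHO (C2) on C1, H-1/H-5 cis, C10 with methyl and OSiEt3, trans-fused spiro-acetonide cyclopropane, methyl acrylate unit on C5 | O=C[C@@H]1[C@H](C(=C)C(=O)OC)[C@@H]2[C@@H](CC[C@]1(C)O[Si](CC)(CC)CC)C23COC(C)(C)OC3 | intermediate
20 | diol: 19 with C2 as CH2OH and the ester as CH2OH | OC[C@@H]1[C@H](C(=C)CO)[C@@H]2[C@@H](CC[C@]1(C)O[Si](CC)(CC)CC)C23COC(C)(C)OC3 | intermediate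
21 | dialdehyde: C2 aldehyde on C1 and 2-substituted acrolein on C5 | O=C[C@@H]1[C@H](C(=C)C=O)[C@@H]2[C@@H](CC[C@]1(C)O[Si](CC)(CC)CC)C23COC(C)(C)OC3 | intermediate
22 | diol-dialdehyde: 21 without the acetonide | O=C[C@@H]1[C@H](C(=C)C=O)[C@@H]2[C@@H](CC[C@]1(C)O[Si](CC)(CC)CC)C2(CO)CO | intermediate
23 | lactol: target skeleton with C2–OH, C13–OH and C10–OSiEt3 | OC[C@@]12COCC3=CO[C@H](O)[C@@H]4[C@H]3[C@@H]1[C@H]2CC[C@]4(C)O[Si](CC)(CC)CC | intermediate
24 | 2,13-di-O-acetyl-10-O-triethylsilyl derivative | CC(=O)OC[C@@]12COCC3=CO[C@H](OC(C)=O)[C@@H]4[C@H]3[C@@H]1[C@H]2CC[C@]4(C)O[Si](CC)(CC)CC | intermediate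
25 | CNP0250836.2 | CC(=O)OC[C@@]12COCC3=CO[C@H](OC(C)=O)[C@@H]4[C@H]3[C@@H]1[C@H]2CC[C@]4(C)O | target

**Totals.** Total step count: 18. Longest linear sequence: 18 steps (from 1).

**Steps most likely to fail**

Step 13. The rearrangement may go astray by hydride shift to the α-siloxy cyclooctanone or by Lewis-acid cleavage of the acetonide. The fallback replaces Lewis-acid epoxide opening by a base-driven pinacol-type shift. It sets out from 16: hydroxyl-directed syn-dihydroxylation (OsO4, TMEDA, CH2Cl2, −78 °C; aq. NaHSO3) should give the all-syn triol F1. Selective mesylation of the less hindered C1 hydroxyl (MsCl, 2,4,6-collidine, 0 °C) gives the hydroxy mesylate F2. Et3Al (CH2Cl2, −78 → 0 °C) drives the stereospecific shift of C10 from C2 to C1 with loss of mesylate, giving the β-hydroxy aldehyde F3. Silylation (Et3SiOTf, 2,6-lutidine) returns to the route at 19.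

Step 10. Ring closure may lose to intermolecular metathesis, or the hindered vinyl carbinol may fail to engage. The fallback closes the ring by carbonyl coupling instead. It sets out from 15: silylation (Et3SiOTf, 2,6-lutidine) gives the silyl ether F4. Ozonolysis of the two vinyl groups (O3, 2 equiv, CH2Cl2–pyridine, −78 °C; Me2S), which should leave the electron-poor acrylate, gives the dialdehyde F5. Intramolecular McMurry coupling with low-valent titanium (TiCl3, Zn–Cu, DME, slow addition, reflux) gives the silylated (Z)-cyclooctene F6. Bu4NF then returns to the route at 16.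

Step 16. The seven-membered ether closure may be too slow, so that the free dialdehyde is lost by self-condensation of the enal, β-elimination of the siloxy group or epimerisation at C1. The fallback closes the ether under base with C2 masked. It sets out from 19: acetalisation (1,2-bis(trimethylsilyloxy)ethane, Me3SiOTf cat., CH2Cl2, −78 °C) gives the dioxolane ester F7. i-Bu2AlH gives the allylic alcohol F8 and MnO2 the enal F9. PPTS in MeOH removes the acetonide, and DBU in MeCN closes the oxepane by oxa-Michael addition to give the oxepane aldehyde F10 (both C4 epimers, which converge). Aqueous AcOH (THF, 40 °C) unmasks C2, and the dialdehyde lactolises to return to the route at 23.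

**Further compounds**

F1 | step 13 | all-syn triol (C1–OH, C2–OH, C10–OH cis) of the cyclooctane | C=C(C(=O)OC)[C@H]1[C@@H](O)[C@@H](O)[C@@](C)(O)CC[C@@H]2[C@@H]1C23COC(C)(C)OC3
F2 | step 13 | C1 mesylate of the triol | C=C(C(=O)OC)[C@H]1[C@@H](OS(C)(=O)=O)[C@@H](O)[C@@](C)(O)CC[C@@H]2[C@@H]1C23COC(C)(C)OC3
F3 | step 13 | ring-contracted β-hydroxy aldehyde (19 without the silyl group) | O=C[C@@H]1[C@H](C(=C)C(=O)OC)[C@@H]2[C@@H](CC[C@]1(C)O)C23COC(C)(C)OC3
F4 | step 10 | triethylsilyl ether of 15 | C=C[C@H](C(=C)C(=O)OC)[C@@H]1[C@@H](CC[C@](C)(O[Si](CC)(CC)CC)C=C)C12COC(C)(C)OC2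
F5 | step 10 | dialdehyde from cleavage of both vinyl groups of F4 | O=C[C@H](C(=C)C(=O)OC)[C@@H]1[C@@H](CC[C@](C)(O[Si](CC)(CC)CC)C=O)C12COC(C)(C)OC2
F6 | step 10 | triethylsilyl ether of 16 | C=C(C(=O)OC)[C@H]1/C=C\[C@@](C)(O[Si](CC)(CC)CC)CC[C@@H]2[C@@H]1C23COC(C)(C)OC3
F7 | step 16 | 1,3-dioxolane acetal of 19 | C1(OCCO1)[C@@H]2[C@H](C(=C)C(=O)OC)[C@@H]3[C@@H](CC[C@]2(C)O[Si](CC)(CC)CC)C34COC(C)(C)OC4
F8 | step 16 | allylic alcohol from F7 | C1(OCCO1)[C@@H]2[C@H](C(=C)CO)[C@@H]3[C@@H](CC[C@]2(C)O[Si](CC)(CC)CC)C34COC(C)(C)OC4
F9 | step 16 | enal from F8 | C1(OCCO1)[C@@H]2[C@H](C(=C)C=O)[C@@H]3[C@@H](CC[C@]2(C)O[Si](CC)(CC)CC)C34COC(C)(C)OC4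
F10 | step 16 | oxepane aldehyde with C2 as dioxolane, C13–OH free (both C4 epimers) | OC[C@@]12COCC(C=O)[C@@H]3[C@@H]1[C@H]2CC[C@](C)(O[Si](CC)(CC)CC)[C@@H]3C4OCCO4
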